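## Analysis of the target

The target is a flavone in which benzo ring A is fused through C4a and C8a to the pyran-4-one ring C, and ring C carries the aryl ring B at C2. There is no stereocentre, so no configuration has to be set or preserved. Ring A is fully substituted, with a free hydroxyl at C5, methoxy groups at C6, C7 and C8 and the fusion carbons C4a and C8a, so four contiguous oxygens must be placed and only O5 may end up free. Ring B is a 2',5'-dihydroxyphenyl group, a free hydroquinone that is easily oxidised to a quinone, above all under base, so its oxygens must stay masked until the last step by groups that can be removed without touching the three methyl ethers. The 5-hydroxyl is hydrogen-bonded to the C4 carbonyl; this makes it the least nucleophilic oxygen, which helps selective alkylation elsewhere, but it also draws Lewis acids next to the C6 methoxy group. The difficulty is the hexasubstituted, oxygen-differentiated ring A, which the classical flavone closure (phenol oxygen onto the side-chain carbonyl) can reach only from a pentaoxygenated acetophenone followed by selective dealkylation. The strategy rests on O5 and O8 being para on ring A, so that ring A can be raised to a quinone with carbonyls at C5 and C8. In the corresponding acylquinone the only unsubstituted ring carbon is the future C8a, next to the acyl carbon C4, so O1–C8a can be formed by adding the side-chain enol oxygen to the ring, the reverse polarity of the usual closure.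

## Retrosynthetic reasoning

**14 to 13.** The two O–benzyl bonds on ring B are cut last. The ring B hydroquinone is the most fragile part of the target and should exist only in the final product. Benzyl is chosen because hydrogenolysis leaves aryl methyl ethers and the chelated phenol alone. The forward step must remove both benzyl groups without reducing the C2=C3 bond.

**13 to 12.** The O8–CH3 bond is cut. This turns ring A into a 5,8-hydroquinone, which is what gives access to the quinone oxidation level. The forward methylation must distinguish O8 from O5, and the hydrogen bond from O5–H to the C4 carbonyl provides that distinction.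

**12 to 9 (through 11 and 10).** The O1–C8a bond is cut, not the usual O1–C2 bond. Cutting O1–C2 would require a methyl ketone with five ring oxygens, and in 9 itself closure through the ortho hydroxyl would lead to a constitutional isomer without oxygen at C5. Cutting O1–C8a leaves hydrogen at the future C8a, so ring A needs only four oxygens and can come from a symmetrical quinone. Forward, 9 is oxidised to acylquinone 10, the enol oxygen adds to the one free quinone carbon, and tautomerisation returns the aromatic ring. Because the product is again an oxidisable hydroquinone, the step is carried on to quinone 11 and then reduced to 12.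

**9 to 4 and 8.** The C2–C3 bond (methyl ketone carbon to ring B acyl carbon) is cut. This is the most convergent cut and joins the two rings by enolate C-acylation. The forward reaction must acylate at carbon while both ring A hydroxyls are free, which the polyanion of 4 allows, so ring A is never protected.

**8 to 7 to 6 to 5.** These are functional-group changes only: acid chloride from acid, acid from benzyl ester, and the ester and ethers from the commercial dihydroxy acid 5.

**4 to 2 and 3.** The C4–C4a bond (acyl to ring) is cut. The two free carbons of quinone 2 are equivalent, so no regiochemical question arises. The forward photoacylation delivers 4 directly as the hydroquinone, with its hydroxyls at the future C5 and C8 and hydrogen at the future C8a.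

**2 to 1.** The two para O–CH3 bonds of 1 are cut oxidatively. This gives the symmetrical quinone from a commercial arene in one step.

## Alternatives that were turned down

**Alternative 1:** Ring B is disconnected instead of ring C. The bonds C5'–C6', C1'–C2' and C2'–C3' are cut, leaving 5-(benzyloxy)-2-ethynyl-6,7,8-trimethoxychromen-4-one A2, the carbene complex pentacarbonyl(1-methoxyprop-2-en-1-ylidene)chromium A3, written (CO)5Cr=C(OMe)CH=CH2, and one of its carbonyl ligands. Forward, a Dötz benzannulation would insert the terminal alkyne and then CO and close the resulting vinylketene to the 4-methoxyphenol 5-(benzyloxy)-2-(2-hydroxy-5-methoxyphenyl)-6,7,8-trimethoxychromen-4-one A1.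
- For: three bonds and a ring form in one step. Terminal alkynes place their substituent beside the new phenol, so the 2',5' pattern is correct and the two ring B oxygens arrive differentiated.
- Against: the hard part of the target is ring A, and A2 must still be made from a pentaoxygenated acetophenone by the classical sequence plus an alkynylation. The alkyne of A2 is conjugated to the chromone carbonyl, so it is electron-poor and a Michael acceptor, the class that inserts least readily and diverts to furans and cyclobutenones. A3 has an unsubstituted vinyl group and polymerises easily. Chromium is used stoichiometrically. The 5'-methyl ether of A1 sits beside three ring A methyl ethers, so it can be removed only by oxidation to the ring B quinone and reduction, followed by debenzylation.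
- Comparison: the alternative is stronger in convergence at the key step. The chosen strategy puts its one uncertain step on ring A, where the difficulty lies, and takes ring B ready-made from 5.

**Alternative 2:** Both O1–C8a and C4–C4a are cut, so ring A appears as a symmetrical aryne. The aryne would be set free by fluoride from 3,4,5,6-tetramethoxy-2-(trimethylsilyl)phenyl trifluoromethanesulfonate A5, and rings B and C come from 3-[2,5-di(propan-2-yloxy)phenyl]prop-2-ynoic acid A6. Forward, the carboxylate of A6 adds to the aryne, the aryl anion attacks its own ester carbonyl (formal insertion into the C–O bond), and the ortho-acylphenoxide closes onto the ynone by 6-endo-dig addition to give 2-[2,5-di(propan-2-yloxy)phenyl]-5,6,7,8-tetramethoxychromen-4-one A4.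
- For: it is the most convergent plan. The aryne is symmetrical, so insertion raises no regiochemical question. A4 is one Lewis-acid step from the target (peri demethylation together with loss of the isopropyl groups).
- Against: A5 is itself a hexasubstituted benzene that needs about five steps from 1, so the substitution problem is moved and not solved. The acyl shift passes through a strained four-membered transition state and competes with protonation of the aryl anion by the acid A6, which stops at the aryl ester. Ring A ends as four like methyl ethers, so the free O5 depends on a chelation-controlled demethylation next to the C6 methoxy group.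
- Comparison: the alternative is stronger in bonds formed per step and in end-game length. The chosen strategy keeps O5 as a free phenol from step 2 onward, draws ring A from quinone 2 in two steps, and reaches 9 by enolate chemistry.

**Alternative 3:** Ring A is disconnected at C5–C4a, leaving 4-{6-[2,5-bis(benzyloxy)phenyl]-4-oxo-4H-pyran-2-yl}-2,3,4-trimethoxycyclobut-2-en-1-one A8. A8 would come from 3,4-dimethoxycyclobut-3-ene-1,2-dione A9 and the C6-metallated form of 2-[2,5-bis(benzyloxy)phenyl]-4H-pyran-4-one A10, followed by O-methylation. Forward, heating A8 opens the four-membered ring to a dienylketene whose ketene carbon closes onto C3 of the pyranone by 6π electrocyclisation (Moore-type rearrangement). Enolisation gives 2-[2,5-bis(benzyloxy)phenyl]-5-hydroxy-6,7,8-trimethoxychromen-4-one A7, which is the same compound as 13.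
- For: all four ring A oxygens come from A9 already differentiated, since the ketene carbonyl becomes the free O5. The pericyclic topology fixes the regiochemistry. A7 is one hydrogenolysis from the target. On end-game economy and on the O5/O8 differentiation this alternative is stronger than the chosen route.
- Against: metallated A10 must be made and used beside an electrophilic pyranone carbonyl that is prone to ring opening, and it must add once to A9. The tertiary alkoxide must then be methylated. Ring opening must rotate the pyranonyl group inward. A10 needs its own synthesis of several steps. Uncertainty is therefore spread over two or three consecutive operations.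
- Comparison: the chosen strategy offers a precursor built by robust reactions from inexpensive materials, a single point of risk, and a classical fallback that reuses 1 and 8.

Key step: step 7

Remark on the chemistry: the 1,3-diketones are drawn as diketo tautomers although they should exist mainly as chelated enols; the enol is the reacting form in step 7.

## Route

Step 1
Reactants: 1 1,2,3,4-tetramethoxybenzene
Product: 2 2,3-dimethoxycyclohexa-2,5-diene-1,4-dione
Conditions: (NH4)2Ce(NO3)6 (2.5 equiv), MeCN/H2O, 0 °C
Reagents that add atoms: water, O
Why: Oxidative demethylation of a para-dimethoxyarene by tetravalent cerium: the arene radical cation is trapped by water at the two mutually para methoxy-bearing carbons and methanol is lost twice; the para-quinone is expected because the two remaining methoxy groups become vinylogous esters of both carbonyls.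

Step 2
Reactants: 2 2,3-dimethoxycyclohexa-2,5-diene-1,4-dione; 3 acetaldehyde
Product: 4 1-(2,5-dihydroxy-3,4-dimethoxyphenyl)ethan-1-one
Conditions: MeCHO (10 equiv), hν (400–450 nm, Pyrex), PhCF3, 10 °C, Ar
Reagents that add atoms: none
Why: Photo-Friedel–Crafts acylation of a 1,4-quinone with an aldehyde: the excited quinone abstracts the formyl hydrogen, the acetyl radical recombines with the semiquinone and the adduct enolises to the acylhydroquinone. The two free carbons of 2 are equivalent, so only one C-acyl product can form, and it arrives at the hydroquinone level that step 7 needs.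

Step 3
Reactants: 5 2,5-dihydroxybenzoic acid
Product: 6 benzyl 2,5-bis(benzyloxy)benzoate
Conditions: BnBr (3.3 equiv), K2CO3, DMF, 60 °C
Reagents that add atoms: benzyl bromide, BrCc1ccccc1
Why: Williamson alkylation of the two phenoxides and the carboxylate in one operation. Benzyl is used on ring B because it is inert to LiN(SiMe3)2, Ag2O and K2CO3 and leaves at the end by hydrogenolysis, which spares aryl methyl ethers.

Step 4
Reactants: 6 benzyl 2,5-bis(benzyloxy)benzoate
Product: 7 2,5-bis(benzyloxy)benzoic acid
Conditions: KOH, MeOH/THF/H2O, reflux; then aq. HCl
Reagents that add atoms: potassium hydroxide, [K+].[OH-]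
Why: Saponification of the benzyl ester by acyl–oxygen cleavage; the aryl benzyl ethers are inert to hydroxide.

Step 5
Reactants: 7 2,5-bis(benzyloxy)benzoic acid
Product: 8 2,5-bis(benzyloxy)benzoyl chloride
Conditions: (COCl)2, DMF (cat.), CH2Cl2, 0 °C → rt; evaporate, use crude
Reagents that add atoms: oxalyl chloride, O=C(Cl)C(=O)Cl
Why: Conversion of the acid into its chloride through the chloroiminium species formed from DMF and (COCl)2; the by-products are gases, so 8 can be used without purification.

Step 6
Reactants: 4 1-(2,5-dihydroxy-3,4-dimethoxyphenyl)ethan-1-one; 8 2,5-bis(benzyloxy)benzoyl chloride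
Product: 9 1-[2,5-bis(benzyloxy)phenyl]-3-(2,5-dihydroxy-3,4-dimethoxyphenyl)propane-1,3-dione
Conditions: 4, LiN(SiMe3)2 (4.2 equiv), THF, −78 → −10 °C, Ar; then 8 (1.0 equiv), −78 °C → rt; cold dil. aq. HCl
Reagents that add atoms: none
Why: Claisen-type C-aroylation of a ketone enolate, run on the polylithiated hydroxyacetophenone: three equivalents of base give the bis(phenoxide) enolate and the fourth takes up the acidic proton of the product diketone. The enolate carbon is the most nucleophilic site of the trianion, so ring A needs no protection, and the cold, brief acidic quench avoids cyclodehydration through the ortho hydroxyl.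

Step 7
Reactants: 9 1-[2,5-bis(benzyloxy)phenyl]-3-(2,5-dihydroxy-3,4-dimethoxyphenyl)propane-1,3-dione
Product: 12 2-[2,5-bis(benzyloxy)phenyl]-5,8-dihydroxy-6,7-dimethoxychromen-4-one, via acylquinone 10 (not isolated), via flavone-5,8-quinone 11 (not isolated)
Conditions: Ag2O (3 equiv), MgSO4, CH2Cl2 (0.01 M), rt, dark, Ar; filter (Celite); then aq. Na2S2O4/EtOAc, rt
Reagents that add atoms: none
Why: Proposed new method: Ag2O should oxidise hydroquinone 9 to acylquinone 10, whose only unsubstituted ring carbon lies beside the acyl group and is the β-carbon of both the quinone enone and the side-chain enone; the enol oxygen of the 1,3-diketone adds there in a 6-endo-trig oxa-Michael addition that forms O1–C8a and closes ring C, and loss of the C8a proton re-aromatises ring A as the 5,8-hydroquinone. That hydroquinone is itself oxidisable and would exchange electrons with unreacted 10, so excess oxidant carries everything on to flavonequinone 11 and Na2S2O4 then returns 12. The closest known reaction types are additions of oxygen, nitrogen and sulfur nucleophiles to 2-acyl-1,4-benzoquinones at the carbon next to the acyl group, and oxidative cyclisations of hydroquinones that run through their quinones. No stereocentre is formed. The step needs attack by oxygen and at C8a only: attack by the diketone carbon would close a four-membered ring, the methoxy-bearing quinone carbons could be reached only through a seven-membered ring, and 1,2-addition to the neighbouring quinone carbonyl is reversible and cannot aromatise, whereas the conjugate adduct is removed by tautomerisation. The classical cyclodehydration through the ortho hydroxyl, which would give an isomer without oxygen at C5, is shut off once that phenol has become a quinone carbonyl and no acid is present. Ring B survives because its hydroquinone is locked as benzyl ethers, which Ag2O does not attack, and high dilution disfavours intermolecular addition of the diketone carbon to 10.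

Step 8
Reactants: 12 2-[2,5-bis(benzyloxy)phenyl]-5,8-dihydroxy-6,7-dimethoxychromen-4-one
Product: 13 2-[2,5-bis(benzyloxy)phenyl]-5-hydroxy-6,7,8-trimethoxychromen-4-one
Conditions: MeI (1.2 equiv), K2CO3 (1.5 equiv), acetone (degassed), Ar, rt → 40 °C
Reagents that add atoms: iodomethane, CI
Why: Williamson O-methylation directed by chelation: the 5-hydroxyl is held by a strong hydrogen bond to the C4 carbonyl and is much less acidic and nucleophilic than the 8-hydroxyl, so a small excess of MeI should alkylate O8 only. Air is excluded because the hydroquinone monoanion is easily oxidised.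

Step 9
Reactants: 13 2-[2,5-bis(benzyloxy)phenyl]-5-hydroxy-6,7,8-trimethoxychromen-4-one
Product: 14 2-(2,5-dihydroxyphenyl)-5-hydroxy-6,7,8-trimethoxychromen-4-one (5,2',5'-trihydroxy-6,7,8-trimethoxyflavone)
Conditions: H2 (1 atm), Pd/C, EtOAc/MeOH, rt; work-up under Ar
Reagents that add atoms: none
Why: Hydrogenolysis of aryl benzyl ethers over palladium on carbon; methyl ethers, the chelated phenol and the C2=C3 bond of the chromone (a vinylogous ester) are not expected to react at one atmosphere. The ring B hydroquinone is set free only in this last step.

## Compound list

1 | 1,2,3,4-tetramethoxybenzene | COc1ccc(OC)c(OC)c1OC | starting material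
2 | 2,3-dimethoxycyclohexa-2,5-diene-1,4-dione | COC1=C(OC)C(=O)C=CC1=O | intermediate
3 | acetaldehyde | CC=O | starting material
4 | 1-(2,5-dihydroxy-3,4-dimethoxyphenyl)ethan-1-one | CC(=O)c1cc(O)c(OC)c(OC)c1O | intermediate
5 | 2,5-dihydroxybenzoic acid | O=C(O)c1cc(O)ccc1O | starting material
6 | benzyl 2,5-bis(benzyloxy)benzoate | O=C(OCc1ccccc1)c1cc(OCc2ccccc2)ccc1OCc1ccccc1 | intermediate
7 | 2,5-bis(benzyloxy)benzoic acid | O=C(O)c1cc(OCc2ccccc2)ccc1OCc1ccccc1 | intermediate
8 | 2,5-bis(benzyloxy)benzoyl chloride | O=C(Cl)c1cc(OCc2ccccc2)ccc1OCc1ccccc1 | intermediate
9 | 1-[2,5-bis(benzyloxy)phenyl]-3-(2,5-dihydroxy-3,4-dimethoxyphenyl)propane-1,3-dione | COc1c(OC)c(O)c(C(=O)CC(=O)c2cc(OCc3ccccc3)ccc2OCc2ccccc2)cc1O | intermediate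
10 | 2-{3-[2,5-bis(benzyloxy)phenyl]-3-oxopropanoyl}-5,6-dimethoxycyclohexa-2,5-diene-1,4-dione | COC1=C(OC)C(=O)C(C(=O)CC(=O)c2cc(OCc3ccccc3)ccc2OCc2ccccc2)=CC1=O | intermediate (not isolated)
11 | 2-[2,5-bis(benzyloxy)phenyl]-6,7-dimethoxychromene-4,5,8-trione | COC1=C(OC)C(=O)C2=C(C1=O)C(=O)C=C(c1cc(OCc3ccccc3)ccc1OCc1ccccc1)O2 | intermediate (not isolated)
12 | 2-[2,5-bis(benzyloxy)phenyl]-5,8-dihydroxy-6,7-dimethoxychromen-4-one | COc1c(OC)c(O)c2c(=O)cc(-c3cc(OCc4ccccc4)ccc3OCc3ccccc3)oc2c1O | intermediate
13 | 2-[2,5-bis(benzyloxy)phenyl]-5-hydroxy-6,7,8-trimethoxychromen-4-one | COc1c(OC)c(O)c2c(=O)cc(-c3cc(OCc4ccccc4)ccc3OCc3ccccc3)oc2c1OC | intermediate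
14 | 2-(2,5-dihydroxyphenyl)-5-hydroxy-6,7,8-trimethoxychromen-4-one | COc1c(OC)c(O)c2c(=O)cc(-c3cc(O)ccc3O)oc2c1OC | target

## Step count and risk

Total step count: 9. Longest linear sequence: 7 steps (steps 3 to 9, from 5); the ring A branch (steps 1 and 2) joins at step 6.

**Step 7 (key step, proposed new method).** The likeliest failure is that the acylquinone does not close at C8a. The chelated enol is a weak nucleophile, and the 6-endo approach requires the acyl group to twist out of the quinone plane. Intermolecular conjugate addition of the diketone carbon to another quinone (oligomerisation) or hydrolytic loss of a quinone methoxy group could then take over. The fallback uses classical flavone chemistry, sets out from 1 and 8 and comes back at 13. Ortho-lithiation of 1 (n-BuLi, TMEDA, THF), borylation with B(OMe)3 and oxidation with H2O2 should give 2,3,4,5-tetramethoxyphenol F1. Friedel–Crafts acetylation with AcOH and BF3·OEt2 at the one free carbon, ortho to the hydroxyl, gives 1-(2-hydroxy-3,4,5,6-tetramethoxyphenyl)ethan-1-one F2. BCl3 in CH2Cl2 (−20 °C → rt), held at the ketone by chelation, cleaves the one methoxy group ortho to the acetyl group and gives the symmetrical 1-(2,6-dihydroxy-3,4,5-trimethoxyphenyl)ethan-1-one F3. Its polylithio derivative (LiN(SiMe3)2, 4 equiv, THF, Ar) is aroylated at carbon with 8 to 1-[2,5-bis(benzyloxy)phenyl]-3-(2,6-dihydroxy-3,4,5-trimethoxyphenyl)propane-1,3-dione F4. Acid-catalysed cyclodehydration (p-TsOH, toluene, 80 °C) closes ring C in the usual sense through either of the two equivalent hydroxyls, the other one remaining as the chelated 5-hydroxyl, and gives 13, so that steps 7 and 8 are bypassed and step 9 finishes the synthesis.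

**Step 2.** The two methoxy donors may lower the hydrogen-abstracting power of the excited quinone, so the reaction may stall, stop at photoreduction without acylation, or acylate the semiquinone on oxygen instead of carbon. The fallback sets out from 2 and comes back at 4. Reduction with aqueous Na2S2O4 gives 2,3-dimethoxybenzene-1,4-diol F5, and Friedel–Crafts C-acetylation with AcOH and BF3·OEt2 (85 °C, Ar) at one of the two equivalent free carbons gives 4.

**Step 6.** Aroylation may occur on the unhindered 5-phenoxide or twice, and the very electron-rich polyanion may be oxidised by traces of air. The fallback sets out from 4 and 8 and comes back at 9 by a Baker–Venkataraman sequence. Both phenols are aroylated (8, 2.2 equiv, pyridine, DMAP cat.) to 2-acetyl-5,6-dimethoxy-1,4-phenylene bis[2,5-bis(benzyloxy)benzoate] F6. KOt-Bu in THF moves the ortho aroyl group from oxygen to the enolate carbon, giving 5-{3-[2,5-bis(benzyloxy)phenyl]-3-oxopropanoyl}-4-hydroxy-2,3-dimethoxyphenyl 2,5-bis(benzyloxy)benzoate F7. LiOH in THF/H2O under Ar, followed by mild acidification, removes the remaining aryl ester and gives 9, with 7 recovered.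

**Step 8.** Base-promoted autoxidation of the hydroquinone monoanion back to the quinone may compete, and forcing the reaction may also methylate the chelated 5-hydroxyl. The fallback sets out from 12 and comes back at 14. Exhaustive methylation (MeI in excess, K2CO3, DMF, 50 °C, Ar) converts 12 into 2-[2,5-bis(benzyloxy)phenyl]-5,6,7,8-tetramethoxychromen-4-one F8. BCl3 in CH2Cl2 (−78 → 0 °C) then removes the 5-methyl group by chelation to the C4 carbonyl together with both benzyl groups, giving 14, so selectivity comes from dealkylation instead of alkylation.

## Further compounds

F1 | step 7 | 2,3,4,5-tetramethoxyphenol | COc1cc(O)c(OC)c(OC)c1OC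
F2 | step 7 | 1-(2-hydroxy-3,4,5,6-tetramethoxyphenyl)ethan-1-one | CC(=O)c1c(O)c(OC)c(OC)c(OC)c1OC
F3 | step 7 | 1-(2,6-dihydroxy-3,4,5-trimethoxyphenyl)ethan-1-one | CC(=O)c1c(O)c(OC)c(OC)c(OC)c1O
F4 | step 7 | 1-[2,5-bis(benzyloxy)phenyl]-3-(2,6-dihydroxy-3,4,5-trimethoxyphenyl)propane-1,3-dione | COc1c(OC)c(O)c(C(=O)CC(=O)c2cc(OCc3ccccc3)ccc2OCc2ccccc2)c(O)c1OC
F5 | step 2 | 2,3-dimethoxybenzene-1,4-diol | COc1c(O)ccc(O)c1OC
F6 | step 6 | 2-acetyl-5,6-dimethoxy-1,4-phenylene bis[2,5-bis(benzyloxy)benzoate] | CC(=O)c1cc(OC(=O)c2cc(OCc3ccccc3)ccc2OCc2ccccc2)c(OC)c(OC)c1OC(=O)c1cc(OCc2ccccc2)ccc1OCc1ccccc1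
F7 | step 6 | 5-{3-[2,5-bis(benzyloxy)phenyl]-3-oxopropanoyl}-4-hydroxy-2,3-dimethoxyphenyl 2,5-bis(benzyloxy)benzoate | COc1c(OC)c(O)c(C(=O)CC(=O)c2cc(OCc3ccccc3)ccc2OCc2ccccc2)cc1OC(=O)c1cc(OCc2ccccc2)ccc1OCc1ccccc1
F8 | step 8 | 2-[2,5-bis(benzyloxy)phenyl]-5,6,7,8-tetramethoxychromen-4-one | COc1c(OC)c(OC)c2c(=O)cc(-c3cc(OCc4ccccc4)ccc3OCc3ccccc3)oc2c1OC
A1 | alternative 1 | 5-(benzyloxy)-2-(2-hydroxy-5-methoxyphenyl)-6,7,8-trimethoxychromen-4-one | COc1ccc(O)c(-c2cc(=O)c3c(OCc4ccccc4)c(OC)c(OC)c(OC)c3o2)c1
A2 | alternative 1 | 5-(benzyloxy)-2-ethynyl-6,7,8-trimethoxychromen-4-one | C#Cc1cc(=O)c2c(OCc3ccccc3)c(OC)c(OC)c(OC)c2o1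
A3 | alternative 1 | pentacarbonyl(1-methoxyprop-2-en-1-ylidene)chromium, (CO)5Cr=C(OMe)CH=CH2 | COC(C=C)=[Cr](=C=O)(=C=O)(=C=O)(=C=O)=C=O
A4 | alternative 2 | 2-[2,5-di(propan-2-yloxy)phenyl]-5,6,7,8-tetramethoxychromen-4-one | COc1c(OC)c(OC)c2c(=O)cc(-c3cc(OC(C)C)ccc3OC(C)C)oc2c1OC
A5 | alternative 2 | 3,4,5,6-tetramethoxy-2-(trimethylsilyl)phenyl trifluoromethanesulfonate | COc1c(OC)c(OC)c([Si](C)(C)C)c(OS(=O)(=O)C(F)(F)F)c1OC
A6 | alternative 2 | 3-[2,5-di(propan-2-yloxy)phenyl]prop-2-ynoic acid | CC(C)Oc1ccc(OC(C)C)c(C#CC(=O)O)c1
A7 | alternative 3 | 2-[2,5-bis(benzyloxy)phenyl]-5-hydroxy-6,7,8-trimethoxychromen-4-one | COc1c(OC)c(O)c2c(=O)cc(-c3cc(OCc4ccccc4)ccc3OCc3ccccc3)oc2c1OC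
A8 | alternative 3 | 4-{6-[2,5-bis(benzyloxy)phenyl]-4-oxo-4H-pyran-2-yl}-2,3,4-trimethoxycyclobut-2-en-1-one | COC1=C(OC)C(OC)(c2cc(=O)cc(-c3cc(OCc4ccccc4)ccc3OCc3ccccc3)o2)C1=O
A9 | alternative 3 | 3,4-dimethoxycyclobut-3-ene-1,2-dione | COC1=C(OC)C(=O)C1=O
A10 | alternative 3 | 2-[2,5-bis(benzyloxy)phenyl]-4H-pyran-4-one | O=c1ccoc(-c2cc(OCc3ccccc3)ccc2OCc2ccccc2)c1
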